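**Plan**

- Retrosynthesis: after removal of the silyl groups, ring C is cut at C3–C4. This reveals a ring A benzaldehyde whose ortho oxygen O1 carries C2 as the substituted carbon of a 1-arylvinyl ether (C2=C3).
- The enol ether is then cut at O1–C2 (Mitsunobu, then loss of HCl), at C2–C3 (chloromethyl addition to a ring B aldehyde) and at the two aryl–carbon bonds of ring B (Sonogashira, Stille).
- Forward: ring B is dressed first (iodination, O-methylation, alkynylation, prenylation, cis-semihydrogenation, silylation) and C3 is added as CH2Cl. Ring B is joined to bis-silylated phloroglucinaldehyde (ring A) through O1–C2, HCl is eliminated, and ring C closes last.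
- Enabling feature: C4 is an aryl ketone carbon ortho to O1 on ring A, and C2 carries one H, O1 and ring B. The flavanone is therefore the formal adduct of the ring A aldehyde C–H across a C2=C3 enol ether, so one hydroacylation makes ring C and the only stereocentre.
- Stereochemistry: (2S) comes from the chiral bisphosphine on rhodium in the ring closure; the Z alkene comes from syn addition of H2 to the aryl alkyne.

Key step: step 11

Assumption: the sense of induction of the rhodium catalyst on this new substrate class cannot be assigned beforehand; whichever antipode of DTBM-SEGPHOS delivers the 2S product is to be used, and the first run settles the choice.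

Abbreviations in names: ArB = 4-methoxy-3-(3-methylbut-2-en-1-yl)-5-[(Z)-3-methyl-3-(triethylsilyloxy)but-1-en-1-yl]phenyl; TES = triethylsilyl; TIPS = triisopropylsilyl.

**Route**

Step 1
Reactants: 1 3-bromo-4-hydroxybenzaldehyde
Product: 2 3-bromo-4-hydroxy-5-iodobenzaldehyde
Conditions: N-iodosuccinimide, cat. CF3CO2H, MeCN, rt
Reagents that add atoms: N-iodosuccinimide, O=C1CCC(=O)N1I
Why: Electrophilic aromatic iodination; the phenol directs to its only free ortho position, the para position being blocked by the formyl group.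

Step 2
Reactants: 2 3-bromo-4-hydroxy-5-iodobenzaldehyde
Product: 3 3-bromo-5-iodo-4-methoxybenzaldehyde
Conditions: MeI, K2CO3, DMF, rt
Reagents that add atoms: iodomethane, CI
Why: Williamson O-methylation of the acidic di-ortho-halogenated phenol.

Step 3
Reactants: 3 3-bromo-5-iodo-4-methoxybenzaldehyde; 4 2-methylbut-3-yn-2-ol
Product: 5 3-bromo-5-(3-hydroxy-3-methylbut-1-yn-1-yl)-4-methoxybenzaldehyde
Conditions: Pd(PPh3)2Cl2 (cat.), CuI (cat.), Et3N, THF, rt
Reagents that add atoms: none
Why: Sonogashira coupling; zerovalent palladium inserts into C–I far faster than into C–Br at room temperature, so only the iodide should couple.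

Step 4
Reactants: 5 3-bromo-5-(3-hydroxy-3-methylbut-1-yn-1-yl)-4-methoxybenzaldehyde; 6 tributyl(3-methylbut-2-en-1-yl)stannane
Product: 7 3-(3-hydroxy-3-methylbut-1-yn-1-yl)-4-methoxy-5-(3-methylbut-2-en-1-yl)benzaldehyde
Conditions: Pd(PPh3)4 (cat.), DMF, 95 °C
Reagents that add atoms: none
Why: Stille coupling of the remaining aryl bromide; reductive elimination at the unsubstituted terminus of the prenyl palladium intermediate should give the linear prenyl arene, and aldehyde, alkyne and tertiary alcohol are tolerated.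

Step 5
Reactants: 7 3-(3-hydroxy-3-methylbut-1-yn-1-yl)-4-methoxy-5-(3-methylbut-2-en-1-yl)benzaldehyde
Product: 8 3-[(Z)-3-hydroxy-3-methylbut-1-en-1-yl]-4-methoxy-5-(3-methylbut-2-en-1-yl)benzaldehyde
Conditions: H2 (1 atm), Pd/CaCO3 poisoned with Pb(OAc)2, quinoline, EtOAc, rt
Reagents that add atoms: none
Why: Lindlar semihydrogenation; syn delivery of H2 on the poisoned surface gives the Z alkene, and the trisubstituted prenyl alkene and the aryl aldehyde are not reduced.

Step 6
Reactants: 8 3-[(Z)-3-hydroxy-3-methylbut-1-en-1-yl]-4-methoxy-5-(3-methylbut-2-en-1-yl)benzaldehyde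
Product: 9 4-methoxy-3-(3-methylbut-2-en-1-yl)-5-[(Z)-3-methyl-3-(triethylsilyloxy)but-1-en-1-yl]benzaldehyde (ArB–CHO)
Conditions: TESOTf, 2,6-lutidine, CH2Cl2, −78 to 0 °C
Reagents that add atoms: triethylsilyl trifluoromethanesulfonate, CC[Si](CC)(CC)OS(=O)(=O)C(F)(F)F
Why: Silyl triflate silylation of the hindered tertiary alcohol, which would otherwise quench the organolithium of step 7.

Step 7
Reactants: 9 ArB–CHO
Product: 11 rac-2-chloro-1-(ArB)ethan-1-ol, via lithium alkoxide 10 (not isolated)
Conditions: ClCH2I, MeLi·LiBr, THF, −78 °C; then AcOH, −78 °C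
Reagents that add atoms: chloroiodomethane, ClCI
Why: Addition of chloromethyllithium generated by iodine–lithium exchange in the presence of the aldehyde (Barbier mode); the cold acid quench keeps the chlorohydrin from closing to the epoxide, and the racemic carbinol centre is removed again in step 10.

Step 8
Reactants: 12 2,4,6-trihydroxybenzaldehyde
Product: 13 2-hydroxy-4,6-bis(triisopropylsilyloxy)benzaldehyde
Conditions: TIPSCl (2.1 equiv), imidazole, DMF, 0 °C to rt
Reagents that add atoms: chlorotriisopropylsilane, CC(C)[Si](Cl)(C(C)C)C(C)C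
Why: Selective phenol silylation; the para OH and one ortho OH react, while the last ortho OH is hydrogen-bonded to the formyl oxygen and stays free, as in the usual 4,6-bis-protection of phloroglucinaldehyde.

Step 9
Reactants: 11 rac-2-chloro-1-(ArB)ethan-1-ol; 13 2-hydroxy-4,6-bis(triisopropylsilyloxy)benzaldehyde
Product: 14 rac-2-[2-chloro-1-(ArB)ethoxy]-4,6-bis(triisopropylsilyloxy)benzaldehyde
Conditions: PPh3, DIAD, THF, 0 °C to rt
Reagents that add atoms: none
Why: Mitsunobu etherification of the acidic salicylaldehyde-type phenol with the secondary benzylic alcohol forms O1–C2; the configuration is irrelevant because C2 becomes sp2 in step 10.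

Step 10
Reactants: 14 rac-2-[2-chloro-1-(ArB)ethoxy]-4,6-bis(triisopropylsilyloxy)benzaldehyde
Product: 15 2-{[1-(ArB)ethenyl]oxy}-4,6-bis(triisopropylsilyloxy)benzaldehyde
Conditions: KOtBu, 18-crown-6, THF, −20 to 0 °C
Reagents that add atoms: none
Why: E2 dehydrochlorination; the only β-hydrogen is the benzylic, oxygen-bearing C2–H, so elimination can give only the 1-arylvinyl aryl ether, and the aldehyde is not enolisable.

Step 11
Reactants: 15 2-{[1-(ArB)ethenyl]oxy}-4,6-bis(triisopropylsilyloxy)benzaldehyde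
Product: 16 (2S)-2-(ArB)-5,7-bis(triisopropylsilyloxy)-2,3-dihydro-4H-chromen-4-one
Conditions: [Rh(cod)Cl]2 (2.5 mol%), DTBM-SEGPHOS (5.5 mol%, antipode that gives the 2S configuration), NaB[3,5-(CF3)2C6H3]4 (5 mol%), 1,4-dioxane, 60 °C
Reagents that add atoms: none
Why: Proposed new method: oxidative addition of the aldehyde C–H bond to the cationic monovalent rhodium bisphosphine gives an acyl rhodium hydride (trivalent rhodium) held next to the C2=C3 enol ether by O1; the hydride migrates to C2, rhodium ends on the unsubstituted C3, and C–C reductive elimination from the seven-membered acyl alkyl rhodacycle forms the C3–C4 bond. The closest known reaction type is the endo-selective, enantioselective rhodium-catalysed intramolecular hydroacylation of 1,1-disubstituted alkenes held ortho to an aryl aldehyde (ortho-(2-substituted allyl)benzaldehydes to 3-substituted tetralones, N-(1-substituted vinyl)indole-2-carbaldehydes to bicyclic ketones); what is new is the oxygen tether, a 1-arylvinyl aryl ether as the alkene. Ring C closes in the 6-endo-trig mode, acyl carbon to terminal alkene carbon. The C2 stereocentre is set in the hydride insertion, where the C2-symmetric ligand differentiates the two faces of the enol ether (catalyst control, the substrate being achiral). The step needs endo over exo regioselectivity and hydroacylation over decarbonylation: the exo path would need a tertiary alkyl rhodium at the fully substituted C2, which 1,1-disubstituted alkenes avoid, and fast insertion of the tethered alkene together with the two ortho oxygen substituents should disfavour loss of CO. The prenyl and the cis-disubstituted silyloxyalkenyl groups are remote, hindered alkenes that should neither insert nor isomerise under these mild conditions.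

Step 12
Reactants: 16 (2S)-2-(ArB)-5,7-bis(triisopropylsilyloxy)-2,3-dihydro-4H-chromen-4-one
Product: 17 (2S)-5,7-dihydroxy-2-{3-[(Z)-3-hydroxy-3-methylbut-1-en-1-yl]-4-methoxy-5-(3-methylbut-2-en-1-yl)phenyl}-2,3-dihydro-4H-chromen-4-one
Conditions: Bu4NF, AcOH (1:1, excess), THF, 0 °C to rt
Reagents that add atoms: none
Why: Fluoride desilylation of the two aryl TIPS ethers and the tertiary TES ether; the acetic acid buffer should prevent base-induced opening of the flavanone to the chalcone, which would racemise C2, and the near-neutral medium spares the tertiary allylic alcohol.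

**Compound list**

1 | 3-bromo-4-hydroxybenzaldehyde | O=Cc1ccc(O)c(Br)c1 | starting material
2 | 3-bromo-4-hydroxy-5-iodobenzaldehyde | O=Cc1cc(Br)c(O)c(I)c1 | intermediate
3 | 3-bromo-5-iodo-4-methoxybenzaldehyde | COc1c(Br)cc(C=O)cc1I | intermediate
4 | 2-methylbut-3-yn-2-ol | CC(C)(O)C#C | starting material
5 | 3-bromo-5-(3-hydroxy-3-methylbut-1-yn-1-yl)-4-methoxybenzaldehyde | COc1c(Br)cc(C=O)cc1C#CC(C)(C)O | intermediate
6 | tributyl(3-methylbut-2-en-1-yl)stannane | CC(C)=CC[Sn](CCCC)(CCCC)CCCC | starting material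
7 | 3-(3-hydroxy-3-methylbut-1-yn-1-yl)-4-methoxy-5-(3-methylbut-2-en-1-yl)benzaldehyde | COc1c(CC=C(C)C)cc(C=O)cc1C#CC(C)(C)O | intermediate
8 | 3-[(Z)-3-hydroxy-3-methylbut-1-en-1-yl]-4-methoxy-5-(3-methylbut-2-en-1-yl)benzaldehyde | COc1c(CC=C(C)C)cc(C=O)cc1/C=C\C(C)(C)O | intermediate
9 | 4-methoxy-3-(3-methylbut-2-en-1-yl)-5-[(Z)-3-methyl-3-(triethylsilyloxy)but-1-en-1-yl]benzaldehyde | COc1c(CC=C(C)C)cc(C=O)cc1/C=C\C(C)(C)O[Si](CC)(CC)CC | intermediate
10 | lithium rac-2-chloro-1-(ArB)ethan-1-olate (not isolated) | COc1c(CC=C(C)C)cc(C(O[Li])CCl)cc1/C=C\C(C)(C)O[Si](CC)(CC)CC | intermediate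
11 | rac-2-chloro-1-{4-methoxy-3-(3-methylbut-2-en-1-yl)-5-[(Z)-3-methyl-3-(triethylsilyloxy)but-1-en-1-yl]phenyl}ethan-1-ol | COc1c(CC=C(C)C)cc(C(O)CCl)cc1/C=C\C(C)(C)O[Si](CC)(CC)CC | intermediate
12 | 2,4,6-trihydroxybenzaldehyde | O=Cc1c(O)cc(O)cc1O | starting material
13 | 2-hydroxy-4,6-bis(triisopropylsilyloxy)benzaldehyde | O=Cc1c(O)cc(O[Si](C(C)C)(C(C)C)C(C)C)cc1O[Si](C(C)C)(C(C)C)C(C)C | intermediate
14 | rac-2-[2-chloro-1-(ArB)ethoxy]-4,6-bis(triisopropylsilyloxy)benzaldehyde | O=Cc1c(OC(CCl)c2cc(CC=C(C)C)c(OC)c(/C=C\C(C)(C)O[Si](CC)(CC)CC)c2)cc(O[Si](C(C)C)(C(C)C)C(C)C)cc1O[Si](C(C)C)(C(C)C)C(C)C | intermediate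
15 | 2-{[1-(ArB)ethenyl]oxy}-4,6-bis(triisopropylsilyloxy)benzaldehyde | O=Cc1c(OC(=C)c2cc(CC=C(C)C)c(OC)c(/C=C\C(C)(C)O[Si](CC)(CC)CC)c2)cc(O[Si](C(C)C)(C(C)C)C(C)C)cc1O[Si](C(C)C)(C(C)C)C(C)C | intermediate
16 | (2S)-2-(ArB)-5,7-bis(triisopropylsilyloxy)-2,3-dihydro-4H-chromen-4-one | COc1c(/C=C\C(C)(C)O[Si](CC)(CC)CC)cc([C@@H]2CC(=O)c3c(O[Si](C(C)C)(C(C)C)C(C)C)cc(O[Si](C(C)C)(C(C)C)C(C)C)cc3O2)cc1CC=C(C)C | intermediate
17 | (2S)-5,7-dihydroxy-2-{3-[(Z)-3-hydroxy-3-methylbut-1-en-1-yl]-4-methoxy-5-(3-methylbut-2-en-1-yl)phenyl}-2,3-dihydro-4H-chromen-4-one | COc1c(/C=C\C(C)(C)O)cc([C@@H]2CC(=O)c3c(O)cc(O)cc3O2)cc1CC=C(C)C | target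

**Count and risks**

Total step count: 12. Longest linear sequence: 11 steps (steps 1–7 and 9–12, from compound 1); step 8 is a one-step side branch.

Steps most likely to fail:

1. Step 11. The hydride may insert in the exo sense and lead to the 2-aryl-2-methylbenzofuran-3-one, the hindered acyl rhodium hydride may lose CO, or face selection at C2 may be poor. The fallback uses known chemistry and closes the same C3–C4 bond with C2 set beforehand. It sets out from 11, which is oxidised with Dess–Martin periodinane to the chloromethyl ketone 2-chloro-1-(ArB)ethan-1-one F1. Asymmetric transfer hydrogenation with RuCl(p-cymene)[(R,R)-TsDPEN] and HCO2H/Et3N should give (S)-2-chloro-1-(ArB)ethan-1-ol F2. Mitsunobu coupling of F2 with 13 (PPh3, DIAD) proceeds with inversion to (R)-2-[2-chloro-1-(ArB)ethoxy]-4,6-bis(triisopropylsilyloxy)benzaldehyde F3. A thiazolium-derived carbene (3-benzyl-5-(2-hydroxyethyl)-4-methylthiazolium chloride, one equivalent of DBU, NaI, 1,4-dioxane, heat) then alkylates its own Breslow intermediate with the primary halide, as known for 2-(2-haloethoxy)benzaldehydes giving chroman-4-ones. The route is rejoined at 16.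

2. Step 10. The alkoxide may attack silicon and strip the aryl silyl ethers of the formyl-bearing ring, or substitution may compete with elimination. The fallback replaces base-induced elimination by an oxidative syn-elimination and sets out from 14. Benzeneselenol with Cs2CO3 in DMF displaces the chloride to give the selenide rac-2-[1-(ArB)-2-(phenylselanyl)ethoxy]-4,6-bis(triisopropylsilyloxy)benzaldehyde F4. One equivalent of mCPBA at −78 °C gives the selenoxide rac-2-[1-(ArB)-2-(phenylseleninyl)ethoxy]-4,6-bis(triisopropylsilyloxy)benzaldehyde F5, which is not isolated; warming with iPr2NH should eliminate towards C2–H. The route is rejoined at 15.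

3. Step 4. Allyl transposition during transmetalation and reductive elimination may give the branched 1,1-dimethylallyl isomer, or the aryl palladium intermediate may add to the alkyne. The fallback inverts the polarity of the partners and sets out from 5. Miyaura borylation (B2pin2, Pd(dppf)Cl2, KOAc, 1,4-dioxane) gives 3-(3-hydroxy-3-methylbut-1-yn-1-yl)-4-methoxy-5-(4,4,5,5-tetramethyl-1,3,2-dioxaborolan-2-yl)benzaldehyde F6. Suzuki-type coupling with 1-bromo-3-methylbut-2-ene (Pd(PPh3)4, aqueous K2CO3, THF) delivers the aryl group to the unsubstituted terminus of the prenyl palladium intermediate. The route is rejoined at 7.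

**Further compounds**

F1 | step 11 | 2-chloro-1-(ArB)ethan-1-one | COc1c(CC=C(C)C)cc(C(=O)CCl)cc1/C=C\C(C)(C)O[Si](CC)(CC)CC
F2 | step 11 | (S)-2-chloro-1-(ArB)ethan-1-ol | COc1c(CC=C(C)C)cc([C@H](O)CCl)cc1/C=C\C(C)(C)O[Si](CC)(CC)CC
F3 | step 11 | (R)-2-[2-chloro-1-(ArB)ethoxy]-4,6-bis(triisopropylsilyloxy)benzaldehyde | O=Cc1c(O[C@@H](CCl)c2cc(CC=C(C)C)c(OC)c(/C=C\C(C)(C)O[Si](CC)(CC)CC)c2)cc(O[Si](C(C)C)(C(C)C)C(C)C)cc1O[Si](C(C)C)(C(C)C)C(C)C
F4 | step 10 | rac-2-[1-(ArB)-2-(phenylselanyl)ethoxy]-4,6-bis(triisopropylsilyloxy)benzaldehyde | O=Cc1c(OC(C[Se]c3ccccc3)c2cc(CC=C(C)C)c(OC)c(/C=C\C(C)(C)O[Si](CC)(CC)CC)c2)cc(O[Si](C(C)C)(C(C)C)C(C)C)cc1O[Si](C(C)C)(C(C)C)C(C)C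
F5 | step 10 | rac-2-[1-(ArB)-2-(phenylseleninyl)ethoxy]-4,6-bis(triisopropylsilyloxy)benzaldehyde | O=Cc1c(OC(C[Se](=O)c3ccccc3)c2cc(CC=C(C)C)c(OC)c(/C=C\C(C)(C)O[Si](CC)(CC)CC)c2)cc(O[Si](C(C)C)(C(C)C)C(C)C)cc1O[Si](C(C)C)(C(C)C)C(C)C
F6 | step 4 | 3-(3-hydroxy-3-methylbut-1-yn-1-yl)-4-methoxy-5-(4,4,5,5-tetramethyl-1,3,2-dioxaborolan-2-yl)benzaldehyde | COc1c(B2OC(C)(C)C(C)(C)O2)cc(C=O)cc1C#CC(C)(C)O
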